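**Plan**

- Ring names: A is the butanoyl-filicinic ring, B the central aromatic ring, C the propanoyl-filicinic ring. Ring C is numbered C-1 (bears the bridging CH2), C-2 (enol C–O), C-3 (CMe2), C-4 (enol C–O), C-5 (bears the propanoyl group), C-6 (ring C=O).
- Retrosynthesis: the bond between ring A and its bridging CH2 is cut first (ortho-quinone methide Michael addition). Ring C is then cut at C-1–C-2 and C-5–C-6. Last, the aryl–CH2 and lactone C–O bonds of a dihydrocoumarin are cut.
- Enabling feature: C-6, C-1, the bridging CH2, the ring B carbon it sits on and that carbon's ortho phenol oxygen are the atoms of a 3,4-dihydrocoumarin, so this phenol oxygen can be the leaving group of a Dieckmann closure. C-2 to C-5 with the propanoyl group are the ring-opened form of 6-ethyl-3,3-dimethylpyran-2,4-dione.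
- Forward order: rings A and B come intact from phlorobutyrophenone (ring A by dearomatising gem-dimethylation). A temporary lactone ring is closed on ring B. Ring C is closed last, in one pot with the union of the two fragments and the opening of the lactone. The A–B methylene bridge is joined afterwards without any ring closure.
- Stereochemistry: the target is achiral. The only stereocentre on the way (C-3 of the acylated lactone) is transient and racemic.

Key step: step 4

Remark: the target is drawn as one of several equivalent enol tautomers and all intermediates are written in the matching tautomer. 1-(2,4,6-Trihydroxyphenyl)butan-1-one is taken as a commercial starting material.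

**Route**

Step 1
Reactants: 1 1-(2,4,6-trihydroxyphenyl)butan-1-one (phlorobutyrophenone); 2 acrylic acid
Product: 3 6-butanoyl-5,7-dihydroxy-3,4-dihydro-2H-chromen-2-one
Conditions: 2 (1.3 equiv), Amberlyst 15, toluene–1,4-dioxane, 100 °C, Dean–Stark
Reagents that add atoms: none
Why: Acid-catalysed Friedel–Crafts conjugate addition of one of the two equivalent free ring carbons to acrylic acid followed by lactonisation is a known route from phloroglucinols to 3,4-dihydrocoumarins; reversible lactonisation should favour the hydroxyl para to the butanoyl group, and the regioisomeric lactone would in any case open to the same phenol in step 4.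

Step 2
Reactants: 4 methyl 2,2-dimethyl-3-oxobutanoate; 5 propanoyl chloride
Product: 6 methyl 2,2-dimethyl-3,5-dioxoheptanoate
Conditions: 4 (2.0 equiv), LiN(SiMe3)2 (2.0 equiv), toluene–THF, −78 °C; then 5 (1.0 equiv), −78 → 0 °C; aq NH4Cl
Reagents that add atoms: none
Why: Crossed Claisen-type C-acylation of the only possible enolate of 4 (the methyl ketone, the other alpha carbon being quaternary) by the acid chloride, with the second equivalent of enolate taking up the acidic proton of the new 1,3-diketone and the excess 4 being recovered.

Step 3
Reactants: 6 methyl 2,2-dimethyl-3,5-dioxoheptanoate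
Product: 7 6-ethyl-3,3-dimethyl-2H-pyran-2,4(3H)-dione
Conditions: TsOH·H2O (5 mol %), toluene, reflux, methanol distilled off
Reagents that add atoms: none
Why: Acid-catalysed enol-lactonisation of a 3,5-dioxo ester (6-exo-trig attack of the 5-enol hydroxyl on the ester) is a known route to pyran-2-ones, here favoured by the gem-dimethyl group and driven by removal of methanol, and the quaternary C-3 holds the product as the 2,4-dione.

Step 4
Reactants: 3 6-butanoyl-5,7-dihydroxy-3,4-dihydro-2H-chromen-2-one; 7 6-ethyl-3,3-dimethyl-2H-pyran-2,4(3H)-dione
Product: 9 2-[(3-butanoyl-2,4,6-trihydroxyphenyl)methyl]-3,5-dihydroxy-4,4-dimethyl-6-propanoylcyclohexa-2,5-dien-1-one, via 3-acyl lactone 8 (not isolated)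
Conditions: LiN(iPr)2 (3.1 equiv), THF, −78 °C; then 7 (1.1 equiv), −78 → 25 °C, then 50 °C; 1 M HCl work-up
Reagents that add atoms: none
Why: Proposed new method: LiN(iPr)2 should first form the two phenoxides of 3, which make the butanoyl ketone a vinylogous carboxylate and so block its alpha-deprotonation, and then the lactone enolate at C-3; this enolate attacks the enol-lactone carbonyl C-2 of 7 (crossed Claisen acylation) and the ring of 7 opens with its enolate oxygen as leaving group, which delivers 8 directly as the lithium 1,3-diketonate. The central carbon of that diketonate (future C-5) then adds to the aryl-lactone carbonyl (future C-6) in a 6-exo-trig Dieckmann closure that forms ring C, and collapse of the adduct expels the phenoxide of ring B, so the temporary lactone ring is opened and the ortho hydroxyl is returned in the same event. The closest known reaction types are the C-acylation of lactone enolates by enol esters, the Dieckmann closures that give syncarpic and filicinic acids from 3,5-dioxo esters, and the Baker-Venkataraman transfer of an aryl ester acyl group to an enolate carbon; their one-pot combination with a pyran-2,4-dione as a four-carbon donor on an unprotected polyphenol is the new element. No stereocentre is formed, because C-3 of 8 becomes the sp2 carbon C-1 of ring C. The step needs carbonyl addition at C-2 of 7 in preference to proton abstraction from its ethyl group or attack at C-4 and C-6, and C- in preference to O-acylation in the closure: the first is secured by C-2 being the only activated (enol ester) acyl carbon of 7 and by addition at −78 °C, the second by the reversibility of O-acylation (the tethered phenoxide re-forms the lactone) against the irreversible formation of the fully delocalised beta-triketone anion of 9, with only the diketonate carbon able to reach the lactone carbonyl through a six-membered transition state and the gem-dimethyl group favouring closure.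

Step 5
Reactants: 9 2-[(3-butanoyl-2,4,6-trihydroxyphenyl)methyl]-3,5-dihydroxy-4,4-dimethyl-6-propanoylcyclohexa-2,5-dien-1-one
Product: 10 2-[[3-butanoyl-5-[(dimethylamino)methyl]-2,4,6-trihydroxyphenyl]methyl]-3,5-dihydroxy-4,4-dimethyl-6-propanoylcyclohexa-2,5-dien-1-one
Conditions: Me2NCH2NMe2 (1.05 equiv), MeCN, 0 → 25 °C
Reagents that add atoms: bis(dimethylamino)methane, CN(C)CN(C)C
Why: Mannich aminomethylation at the only unsubstituted carbon of ring B, which is flanked by two hydroxyls, with the acidic triketone of 9 itself ionising the aminal to the iminium ion.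

Step 6
Reactants: 1 1-(2,4,6-trihydroxyphenyl)butan-1-one
Product: 11 2-butanoyl-3,5-dihydroxy-4,4-dimethylcyclohexa-2,5-dien-1-one (butanoylfilicinic acid)
Conditions: MeI (2.2 equiv), NaOMe (3 equiv), MeOH, 0 → 25 °C
Reagents that add atoms: iodomethane, CI
Why: Dearomatising C,C-dimethylation of the acylphloroglucinol anion at one ring carbon is the classical preparation of acylfilicinic acids, the second methyl group entering at the already methylated carbon to give the gem-dimethyl cyclohexadienone.

Step 7
Reactants: 10 2-[[3-butanoyl-5-[(dimethylamino)methyl]-2,4,6-trihydroxyphenyl]methyl]-3,5-dihydroxy-4,4-dimethyl-6-propanoylcyclohexa-2,5-dien-1-one; 11 2-butanoyl-3,5-dihydroxy-4,4-dimethylcyclohexa-2,5-dien-1-one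
Product: 12 2-butanoyl-6-[[3-butanoyl-5-[(2,6-dihydroxy-3,3-dimethyl-4-oxo-5-propanoylcyclohexa-1,5-dien-1-yl)methyl]-2,4,6-trihydroxyphenyl]methyl]-3,5-dihydroxy-4,4-dimethylcyclohexa-2,5-dien-1-one (target)
Conditions: 11 (1.5 equiv), 1,4-dioxane, 70 °C, N2 sweep
Reagents that add atoms: none
Why: Loss of dimethylamine from the phenolic Mannich base (helped by protonation by the acidic 11) gives the ortho-quinone methide of ring B, which is captured by the free enol carbon of 11 in a Michael addition and rearomatises, the standard way to methylene-bridged acylphloroglucinols.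

**Compound list**

1 | 1-(2,4,6-trihydroxyphenyl)butan-1-one (phlorobutyrophenone) | CCCC(=O)c1c(O)cc(O)cc1O | starting material
2 | acrylic acid (prop-2-enoic acid) | C=CC(=O)O | starting material
3 | 6-butanoyl-5,7-dihydroxy-3,4-dihydro-2H-chromen-2-one | CCCC(=O)c1c(O)cc2OC(=O)CCc2c1O | intermediate
4 | methyl 2,2-dimethyl-3-oxobutanoate | CC(=O)C(C)(C)C(=O)OC | starting material
5 | propanoyl chloride | CCC(=O)Cl | starting material
6 | methyl 2,2-dimethyl-3,5-dioxoheptanoate | CCC(=O)CC(=O)C(C)(C)C(=O)OC | intermediate
7 | 6-ethyl-3,3-dimethyl-2H-pyran-2,4(3H)-dione | CCC1=CC(=O)C(C)(C)C(=O)O1 | intermediate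
8 | 6-butanoyl-3-(2,2-dimethyl-3,5-dioxoheptanoyl)-5,7-dihydroxy-3,4-dihydro-2H-chromen-2-one (racemic, present as its lithium salt, not isolated) | CCC(=O)CC(=O)C(C)(C)C(=O)C1Cc2c(O)c(C(=O)CCC)c(O)cc2OC1=O | intermediate
9 | 2-[(3-butanoyl-2,4,6-trihydroxyphenyl)methyl]-3,5-dihydroxy-4,4-dimethyl-6-propanoylcyclohexa-2,5-dien-1-one | CCCC(=O)c1c(O)cc(O)c(CC2=C(O)C(C)(C)C(O)=C(C(=O)CC)C2=O)c1O | intermediate
10 | 2-[[3-butanoyl-5-[(dimethylamino)methyl]-2,4,6-trihydroxyphenyl]methyl]-3,5-dihydroxy-4,4-dimethyl-6-propanoylcyclohexa-2,5-dien-1-one | CCCC(=O)c1c(O)c(CN(C)C)c(O)c(CC2=C(O)C(C)(C)C(O)=C(C(=O)CC)C2=O)c1O | intermediate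
11 | 2-butanoyl-3,5-dihydroxy-4,4-dimethylcyclohexa-2,5-dien-1-one (butanoylfilicinic acid) | CCCC(=O)C1=C(O)C(C)(C)C(O)=CC1=O | intermediate
12 | 2-butanoyl-6-[[3-butanoyl-5-[(2,6-dihydroxy-3,3-dimethyl-4-oxo-5-propanoylcyclohexa-1,5-dien-1-yl)methyl]-2,4,6-trihydroxyphenyl]methyl]-3,5-dihydroxy-4,4-dimethylcyclohexa-2,5-dien-1-one | CCCC(=O)C1=C(O)C(C)(C)C(O)=C(Cc2c(O)c(CC3=C(O)C(C)(C)C(O)=C(C(=O)CC)C3=O)c(O)c(C(=O)CCC)c2O)C1=O | target

**Step count and risks**

Total step count: 7.
Longest linear sequence: 5 steps (4 → 6 → 7 → 9 → 10 → 12).

Steps most likely to fail: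

1. Step 4 (proposed method). The lactone enolate may take a proton from the 6-ethyl group of 7 instead of adding to its hindered enol-lactone carbonyl. The chain may also stall after O-acylation, so that ring C does not close. The fallback uses known chemistry only, sets out from 1 and comes back to the route at 9. Ring C is then taken from the aromatic series. Commercial 1-(2,4,6-trihydroxyphenyl)propan-1-one is gem-dimethylated (MeI, NaOMe, MeOH) to 3,5-dihydroxy-4,4-dimethyl-2-propanoylcyclohexa-2,5-dien-1-one F1. Compound 1 is aminomethylated once with Me2NCH2NMe2 to 1-[3-[(dimethylamino)methyl]-2,4,6-trihydroxyphenyl]butan-1-one F2. Heating F2 with F1 in 1,4-dioxane (ortho-quinone methide Michael addition) should give 9, from which steps 5 to 7 follow unchanged.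

2. Step 7. Under amine and heat the bridge between rings B and C that is already in place may open by retro-Michael cleavage and exchange its filicinic unit, so that the two acyl types scramble. Capture of the quinone methide may also be incomplete. The fallback sets out from 9 (with 11) and comes back at 12. Compound 9 is formylated at the free carbon of ring B (Duff reaction: hexamethylenetetramine, CF3CO2H, 70 °C, then aq HCl) to 3-butanoyl-5-[(2,6-dihydroxy-3,3-dimethyl-4-oxo-5-propanoylcyclohexa-1,5-dien-1-yl)methyl]-2,4,6-trihydroxybenzaldehyde F3. F3 is then joined to 11 by organocatalytic reductive alkylation (Hantzsch ester, L-proline cat., CH2Cl2, 25 °C). This is a Knoevenagel condensation followed by transfer hydrogenation of the alkylidene, and it should give 12 near neutrality without amine base or heating.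

3. Step 1. Lactonisation may go to the wrong hydroxyl, the ring may be alkylated twice, or the acyl-deactivated ring may react sluggishly while acrylic acid polymerises. The fallback sets out from 1 and comes back at 3. The unchelated para hydroxyl of 1 is esterified with propiolic acid (DCC, CH2Cl2, 0 °C) to 4-butanoyl-3,5-dihydroxyphenyl prop-2-ynoate F4. Intramolecular hydroarylation of the alkyne (Pd(OAc)2 cat., CF3CO2H–CH2Cl2, 25 °C) closes the coumarin 6-butanoyl-5,7-dihydroxy-2H-chromen-2-one F5 with the lactone oxygen fixed para to the butanoyl group. Hydrogenation of the 3,4-double bond (H2, Pd on carbon, EtOAc) gives 3.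

**Further compounds**

F1 | step 4 | 3,5-dihydroxy-4,4-dimethyl-2-propanoylcyclohexa-2,5-dien-1-one (propanoylfilicinic acid) | CCC(=O)C1=C(O)C(C)(C)C(O)=CC1=O
F2 | step 4 | 1-[3-[(dimethylamino)methyl]-2,4,6-trihydroxyphenyl]butan-1-one | CCCC(=O)c1c(O)cc(O)c(CN(C)C)c1O
F3 | step 7 | 3-butanoyl-5-[(2,6-dihydroxy-3,3-dimethyl-4-oxo-5-propanoylcyclohexa-1,5-dien-1-yl)methyl]-2,4,6-trihydroxybenzaldehyde | CCCC(=O)c1c(O)c(C=O)c(O)c(CC2=C(O)C(C)(C)C(O)=C(C(=O)CC)C2=O)c1O
F4 | step 1 | 4-butanoyl-3,5-dihydroxyphenyl prop-2-ynoate | CCCC(=O)c1c(O)cc(OC(=O)C#C)cc1O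
F5 | step 1 | 6-butanoyl-5,7-dihydroxy-2H-chromen-2-one | CCCC(=O)c1c(O)cc2OC(=O)C=Cc2c1O
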